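## Retrosynthetic overview

1. The target is opened by a retro enolate [2,3]-Wittig shift to a 13-membered α-(butenolidylmethoxy) ketone. In the forward sense this one step makes C7–C8, the C8 carbinol, the C11=C13 methylene and the ten-membered ring.
2. The 13-membered ether comes from an intramolecular oxa-Michael/E1cB etherification of a C8 alcohol onto an α-methylene-β-acyloxy-γ-lactone, itself from a Morita–Baylis–Hillman adduct of a C7 aldehyde.
3. C4–C7 come from D-tartrate acetonide (C5, C6), with C4 set by chelation-controlled MeMgBr addition. C8–C10 and C1–C3 come from (S)-β-citronellene (C10), joined at C3–C4 by a Weinreb ketone synthesis. The ester comes from (R)-2-methylbutanoic acid.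
4. Ring order: γ-lactone (step 8), then 13-membered oxacycle (step 11), then ten-membered carbocycle (step 13).

Assumption: (S)-β-citronellene, dimethyl 2,3-O-isopropylidene-D-tartrate and (R)-2-methylbutanoic acid are bought enantiopure; locants C1–C15 are those of the target skeleton (C4 carbinol with methyl C15, C5 ester, C6 lactone oxygen, C7, C8 carbinol, C9 ketone, C10 with methyl C14, C11=C13 methylene, C12 lactone carbonyl).

## Route

Step 1
Reactants: 1 (S)-3,7-dimethylocta-1,6-diene ((S)-β-citronellene)
Product: 3 (S)-4-methylhex-5-en-1-ol, via (S)-4-methylhex-5-enal 2 (not isolated)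
Conditions: O3 (1.0 equiv, Sudan Red 7B end point), CH2Cl2/MeOH 4:1, −78 °C; then NaBH4, −78 → 25 °C
Reagents that add atoms: ozone, [O-][O+]=O
Why: Chemoselective ozonolysis, since the trisubstituted alkene reacts far faster than the vinyl group, followed by in-situ borohydride reduction; the C10 stereocentre is not touched.

Step 2
Reactants: 3 (S)-4-methylhex-5-en-1-ol
Product: 4 (S)-6-bromo-3-methylhex-1-ene
Conditions: CBr4, PPh3, CH2Cl2, 0 °C
Reagents that add atoms: carbon tetrabromide, BrC(Br)(Br)Br
Why: Appel reaction of a primary alcohol under neutral conditions, with no effect on the alkene or the stereocentre.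

Step 3
Reactants: 5 dimethyl (4S,5S)-2,2-dimethyl-1,3-dioxolane-4,5-dicarboxylate
Product: 6 (4S,5S)-N4,N5-dimethoxy-N4,N5,2,2-tetramethyl-1,3-dioxolane-4,5-dicarboxamide
Conditions: MeNH(OMe)·HCl, i-PrMgCl, THF, −20 → 0 °C
Reagents that add atoms: N,O-dimethylhydroxylamine hydrochloride, CNOC.Cl
Why: Weinreb amide formation by ester aminolysis with the magnesium amide; the trans-acetonide stereocentres (future C5 and C6) are configurationally stable under these conditions.

Step 4
Reactants: 4 (S)-6-bromo-3-methylhex-1-ene; 6 (4S,5S)-N4,N5-dimethoxy-N4,N5,2,2-tetramethyl-1,3-dioxolane-4,5-dicarboxamide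
Product: 8 (4S,5S)-N-methoxy-N,2,2-trimethyl-5-[(5S)-5-methylhept-6-enoyl]-1,3-dioxolane-4-carboxamide, via [(S)-4-methylhex-5-en-1-yl]magnesium bromide 7 (not isolated)
Conditions: Mg, THF, 0 °C; then 6 (1.0 equiv), THF, −78 → 0 °C; aq. NH4Cl
Reagents that add atoms: none
Why: Grignard formation then Weinreb ketone synthesis forms C3–C4; the chelated tetrahedral intermediate stops over-addition, one equivalent leaves the second amide intact, and the two amides are equivalent by the C2 axis.

Step 5
Reactants: 8 (4S,5S)-N-methoxy-N,2,2-trimethyl-5-[(5S)-5-methylhept-6-enoyl]-1,3-dioxolane-4-carboxamide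
Product: 9 (4S,5S)-5-[(2R,6S)-2-hydroxy-6-methyloct-7-en-2-yl]-N-methoxy-N,2,2-trimethyl-1,3-dioxolane-4-carboxamide
Conditions: MeMgBr (1.3 equiv), MgBr2·OEt2, CH2Cl2/Et2O, −78 °C
Reagents that add atoms: methylmagnesium bromide, C[Mg]Br
Why: Cram-chelate-controlled Grignard addition: Mg bridges the ketone oxygen and the adjacent dioxolane oxygen, and methyl enters from the C5–H side to give the 4R tertiary alcohol; the ketone reacts faster than the Weinreb amide at −78 °C.

Step 6
Reactants: 9 (4S,5S)-5-[(2R,6S)-2-hydroxy-6-methyloct-7-en-2-yl]-N-methoxy-N,2,2-trimethyl-1,3-dioxolane-4-carboxamide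
Product: 10 (4S,5S)-5-[(2R,6S)-2-hydroxy-6-methyloct-7-en-2-yl]-2,2-dimethyl-1,3-dioxolane-4-carbaldehyde
Conditions: i-Bu2AlH (2.5 equiv), THF, −78 °C; then MeOH, aq. NH4Cl
Reagents that add atoms: none
Why: Weinreb amide reduction stops at the aldehyde (C7) through the stable aluminium hemiaminal; the trans-acetonide blocks lactol formation with the C4 hydroxyl and is the thermodynamic epimer at C6.

Step 7
Reactants: 10 (4S,5S)-5-[(2R,6S)-2-hydroxy-6-methyloct-7-en-2-yl]-2,2-dimethyl-1,3-dioxolane-4-carbaldehyde; 11 methyl acrylate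
Product: 12 methyl 2-[hydroxy(dioxolanyl)methyl]prop-2-enoate, the C7 adduct of 10 (both C7 epimers; C4, C5, C6, C10 as in 10)
Conditions: methyl acrylate (3 equiv), DABCO (1 equiv), 1,4-dioxane/H2O 1:1, 25 °C, 3 d
Reagents that add atoms: none
Why: Morita–Baylis–Hillman reaction of an activated α-alkoxy aldehyde installs C11, C12 and C13 in one step; the new C7 carbinol centre need not be controlled because it becomes sp2 in step 11.

Step 8
Reactants: 12 Morita–Baylis–Hillman adduct
Product: 13 (5R)-5-[(1S,2R,6S)-1,2-dihydroxy-2,6-dimethyloct-7-en-1-yl]-4-hydroxy-3-methylideneoxolan-2-one (both epimers at the ring carbinol C7)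
Conditions: TFA/H2O 4:1, 0 → 25 °C
Reagents that add atoms: none
Why: Acid-catalysed acetonide hydrolysis followed by lactonization; the γ-hydroxyl (O6) closes the five-membered lactone in preference to the δ-hydroxyl, which differentiates O6 (ring) from O5 (free) without any stereocentre being touched.

Step 9
Reactants: 13 lactone triol; 14 (R)-2-methylbutanoic acid
Product: 16 O5,O7-bis[(R)-2-methylbutanoyl] derivative of 13 (C4–OH free), via (R)-2-methylbutanoyl chloride 15 (not isolated)
Conditions: 14 (2.6 equiv), (COCl)2, cat. DMF, CH2Cl2, 0 °C; then 13, pyridine, CH2Cl2, 0 → 25 °C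
Reagents that add atoms: none
Why: Esterification through the acid chloride acylates both secondary hydroxyls and leaves the tertiary C4–OH; the O5 ester is the one kept in the target, the O7 ester is the leaving group for step 11, and pyridine without DMAP avoids SN2' scrambling of the allylic ester and ketene-type racemisation of the acyl group.

Step 10
Reactants: 16 bis-ester
Product: 17 8,9-diol of 16 (vinyl group converted to CH(OH)CH2OH; both C9 epimers)
Conditions: K2OsO2(OH)4 (2 mol %), NMO, citric acid, t-BuOH/H2O 1:1, 25 °C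
Reagents that add atoms: N-methylmorpholine N-oxide, C[N+]1([O-])CCOCC1; water, O
Why: Upjohn dihydroxylation is chemoselective for the electron-rich vinyl group over the electron-poor, hindered exocyclic methylene; citric acid keeps the amine by-product protonated, and the C9 centre is erased in step 12.

Step 11
Reactants: 17 diol bis-ester
Product: 18 13-membered cyclic ether (ring atoms C9, C8, O, C13, C11, C7, C6, C5, C4, C3, C2, C1, C10) carrying the C7=C11 butenolide, C9–OH (both epimers), the C5 (R)-2-methylbutanoate and C4–OH; 4R,5S,6R,10S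
Conditions: Cs2CO3, MeCN, 0.002 M, 25–40 °C
Reagents that add atoms: none
Why: Intramolecular oxa-Michael addition/E1cB elimination (SN2' allylic etherification): the primary C8 alkoxide adds to the exocyclic methylene and the lactone enolate expels the C7 carboxylate, giving the butenolide and the macrocycle; the hindered C9 and C4 hydroxyls compete poorly.

Step 12
Reactants: 18 macrocyclic ether alcohol
Product: 19 C9 ketone of 18 (α-allyloxy ketone; 4R,5S,6R,10S)
Conditions: Dess–Martin periodinane, CH2Cl2, 0 → 25 °C
Reagents that add atoms: none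
Why: Dess–Martin oxidation of the only secondary alcohol (the tertiary C4–OH is inert) under near-neutral conditions that do not epimerise C10.

Step 13
Reactants: 19 macrocyclic α-allyloxy ketone
Product: 21 target CNP0339940.1, via dibutylboron enolate 20 (not isolated)
Conditions: Bu2BOTf (2.5 equiv), i-Pr2NEt (3 equiv), CH2Cl2, −78 → 25 °C; then pH 7 buffer, MeOH
Reagents that add atoms: none
Why: Enolate [2,3]-Wittig rearrangement as a 13 → 10 ring contraction: kinetic boron enolisation occurs at the α-alkoxy CH2 (C8), C8 bonds to the butenolide β-carbon C7 anti to the C5-bearing substituent on C6 (trans-lactone, 7S) with C9 exo in the five-membered envelope (8S), and the C13–O bond breaks to release the C8 hydroxyl and the exocyclic methylene.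

## Compound list

1 | (S)-3,7-dimethylocta-1,6-diene ((S)-β-citronellene) | C=C[C@@H](C)CCC=C(C)C | starting material
2 | (S)-4-methylhex-5-enal | C=C[C@@H](C)CCC=O | intermediate
3 | (S)-4-methylhex-5-en-1-ol | C=C[C@@H](C)CCCO | intermediate
4 | (S)-6-bromo-3-methylhex-1-ene | C=C[C@@H](C)CCCBr | intermediate
5 | dimethyl (4S,5S)-2,2-dimethyl-1,3-dioxolane-4,5-dicarboxylate (dimethyl 2,3-O-isopropylidene-D-tartrate) | COC(=O)[C@H]1OC(C)(C)O[C@@H]1C(=O)OC | starting material
6 | (4S,5S)-N4,N5-dimethoxy-N4,N5,2,2-tetramethyl-1,3-dioxolane-4,5-dicarboxamide | CON(C)C(=O)[C@H]1OC(C)(C)O[C@@H]1C(=O)N(C)OC | intermediate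
7 | [(S)-4-methylhex-5-en-1-yl]magnesium bromide | C=C[C@@H](C)CCC[Mg]Br | intermediate
8 | (4S,5S)-N-methoxy-N,2,2-trimethyl-5-[(5S)-5-methylhept-6-enoyl]-1,3-dioxolane-4-carboxamide | C=C[C@@H](C)CCCC(=O)[C@H]1OC(C)(C)O[C@@H]1C(=O)N(C)OC | intermediate
9 | (4S,5S)-5-[(2R,6S)-2-hydroxy-6-methyloct-7-en-2-yl]-N-methoxy-N,2,2-trimethyl-1,3-dioxolane-4-carboxamide | C=C[C@@H](C)CCC[C@@](C)(O)[C@H]1OC(C)(C)O[C@@H]1C(=O)N(C)OC | intermediate
10 | (4S,5S)-5-[(2R,6S)-2-hydroxy-6-methyloct-7-en-2-yl]-2,2-dimethyl-1,3-dioxolane-4-carbaldehyde | C=C[C@@H](C)CCC[C@@](C)(O)[C@H]1OC(C)(C)O[C@@H]1C=O | intermediate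
11 | methyl acrylate | C=CC(=O)OC | starting material
12 | methyl 2-[hydroxy(dioxolanyl)methyl]prop-2-enoate from 10 (both C7 epimers; target-locant configuration 4R,5S,6R,10S) | C=C[C@@H](C)CCC[C@@](C)(O)[C@H]1OC(C)(C)O[C@@H]1C(O)C(=C)C(=O)OC | intermediate
13 | (5R)-5-[(1S,2R,6S)-1,2-dihydroxy-2,6-dimethyloct-7-en-1-yl]-4-hydroxy-3-methylideneoxolan-2-one (both epimers at ring C4 = C7) | C=C[C@@H](C)CCC[C@@](C)(O)[C@@H](O)[C@@H]1OC(=O)C(=C)C1O | intermediate
14 | (R)-2-methylbutanoic acid | CC[C@@H](C)C(=O)O | starting material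
15 | (R)-2-methylbutanoyl chloride | CC[C@@H](C)C(=O)Cl | intermediate
16 | O5,O7-bis[(R)-2-methylbutanoyl] derivative of 13 (C4–OH free; both C7 epimers) | C=C[C@@H](C)CCC[C@@](C)(O)[C@@H](OC(=O)[C@H](C)CC)[C@@H]1OC(=O)C(=C)C1OC(=O)[C@H](C)CC | intermediate
17 | 8,9-diol of 16 (both C9 epimers) | OCC(O)[C@@H](C)CCC[C@@](C)(O)[C@@H](OC(=O)[C@H](C)CC)[C@@H]1OC(=O)C(=C)C1OC(=O)[C@H](C)CC | intermediate
18 | 13-membered C8–O–C13 cyclic ether with C7=C11 butenolide, C9–OH (both epimers), C5 (R)-2-methylbutanoate, C4–OH; 4R,5S,6R,10S | OC1COCC2=C[C@@H](OC2=O)[C@H](OC(=O)[C@H](C)CC)[C@](C)(O)CCC[C@@H]1C | intermediate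
19 | C9 ketone of 18 (macrocyclic α-allyloxy ketone); 4R,5S,6R,10S | O=C1COCC2=C[C@@H](OC2=O)[C@H](OC(=O)[C@H](C)CC)[C@](C)(O)CCC[C@@H]1C | intermediate
20 | C8=C9 dibutylboron enolate of 19 (C4–O–BBu2) | CCCCB(CCCC)OC1=COCC2=C[C@@H](OC2=O)[C@H](OC(=O)[C@H](C)CC)[C@](C)(OB(CCCC)CCCC)CCC[C@@H]1C | intermediate
21 | CNP0339940.1 (4R,5S,6R,7S,8S,10S; (R)-2-methylbutanoate at O5) | C=C1C(=O)O[C@@H]2[C@@H]1[C@H](O)C(=O)[C@@H](C)CCC[C@@](C)(O)[C@H]2OC(=O)[C@H](C)CC | target

## Step count and risks

Total steps: 13. Longest linear sequence: 12 steps (1 to 21 through steps 1, 2 and 4–13).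

Three steps most likely to fail, in order of risk:

**Step 13 (ring-contracting [2,3]-Wittig shift).** The face selectivity at C7 and C8 rests on a transition-state argument, and a competing [3,3] shift or enolisation toward C10 is possible. The fallback sets out from 17 and abandons the sigmatropic step for a metal-mediated macrocyclic allylation. IBX (EtOAc, 70 °C) oxidises the 8,9-diol to the C8-aldehyde/C9-ketone, the 2-oxoaldehyde bis-ester F1. Pd(PPh3)4 (cat.) and InI in THF at high dilution then convert the C7 allylic ester into an allylindium that adds through C7 to the C8 aldehyde (umpolung Barbier-type allylation, chair transition state). This forms C7–C8, the C8 carbinol and the exocyclic methylene, and comes back to the route at 21.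

**Step 11 (macrocyclic oxa-Michael/E1cB etherification).** A carbonate base may not generate enough alkoxide, or the carboxylate may transpose. The fallback sets out from 17 and replaces the conjugate addition by an SN2 alkylation of a tin acetal. MgBr2·OEt2 (CH2Cl2, 0 °C) displaces the C7 carboxylate in SN2' fashion to give the α-(bromomethyl)butenolide diol F2. Its dibutylstannylene acetal (Bu2SnO, toluene, reflux) is then alkylated at the primary oxygen by the allylic bromide (CsF, DMF, 0.002 M). This comes back to the route at 18.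

**Step 5 (chelation-controlled methyl addition).** If non-chelation control dominates, the C4 epimer forms. The fallback sets out from 6 and reverses the order in which the two C4 substituents arrive. MeMgBr (1.0 equiv, THF, −78 °C) first gives the methyl ketone Weinreb amide F3, to which Grignard reagent 7 is then added. The same facial preference that gave the wrong epimer from 8 now delivers the 4R alcohol, and the sequence comes back to the route at 9.

## Further compounds

F1 | step 13 | 2-oxoaldehyde bis-ester (C8 aldehyde, C9 ketone; otherwise as 17) | O=CC(=O)[C@@H](C)CCC[C@@](C)(O)[C@@H](OC(=O)[C@H](C)CC)[C@@H]1OC(=O)C(=C)C1OC(=O)[C@H](C)CC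
F2 | step 11 | α-(bromomethyl)butenolide diol (C13 bromide, C7=C11; C5 ester, C4–OH, 8,9-diol) | OCC(O)[C@@H](C)CCC[C@@](C)(O)[C@@H](OC(=O)[C@H](C)CC)[C@@H]1OC(=O)C(CBr)=C1
F3 | step 5 | (4S,5S)-5-acetyl-N-methoxy-N,2,2-trimethyl-1,3-dioxolane-4-carboxamide | CC(=O)[C@H]1OC(C)(C)O[C@@H]1C(=O)N(C)OC
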